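## Structural features

The target is a 2,3-dihydro-1-benzofuran-6(5H)-one (benzofuran numbering O1, C2, C3, C3a, C4–C7, C7a). Ring A is a linearly conjugated cyclohexa-2,4-dienone (C6=O, C7=C7a, C3a=C4); ring B is a dihydrofuran fused at C3a–C7a, whose oxygen O1 forms a vinylogous ester with C6=O. The only sp3 carbon of ring A, C5, lies between the carbonyl carbon C6 and the vinyl carbon C4 and carries both a methoxy and an allyl group. C2 (R, 3,4-dimethoxyphenyl) and C3 (R, methyl) are adjacent and trans; C5 (S) is separated from them by the planar sp2 carbons C3a and C4, with allyl on the face of the aryl group and methoxy on the face of the methyl group. Ring A is a blocked keto tautomer of a resorcinol-type phenol: it cannot aromatise by proton shift, but allyl can leave C5 by [3,3] shifts (Cope to C3a, retro-Claisen to O6), and a further Claisen shift to the free C7 would end in a phenol. The C2–O1 bond is a benzylic ether of an electron-rich arene with a vinylogous carboxylate as leaving group and can ionise under acid; the terminal alkene, the enol ether and the aryl methyl ethers exclude hydrogenation, strong electrophiles and ether-cleaving Lewis acids late in the route. The real difficulty is C5: a fully substituted O,C-bearing carbon in a non-aromatic ring, whose configuration must be fixed relative to stereocentres that cannot reach it through space or through the ring.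

## Logic of the disconnections

**7 ⇒ 6.** The O–CH3 bond of the C5 methoxy group is cut. This exposes a tertiary alcohol next to the C6 carbonyl, i.e. an oxygen that can be traced back to a carbonyl oxygen. The gain is that the methyl ether need not be present when the quaternary carbon is made. The demand on the forward step is methylation without an alkoxide (which would trigger an anionic oxy-Cope shift of allyl to C3a) and without acid (which would ionise C2–O1).

**6 ⇒ 4 (key disconnection).** The C5–CH2 bond to the allyl group is cut with reversed polarity: C5 becomes a carbonyl carbon of a vicinal dione and allyl the nucleophile. At the phenol oxidation level C5 is one of four competing nucleophilic sites (O6, C7, C3a, C5). At the quinone level it is a single electrophilic carbon in a ring that is already non-aromatic; the two carbonyls are differentiated by O1, and the dione offers a two-point binding site for a chiral Lewis acid. Such a bound catalyst is the only control element that can reach a stereocentre this remote from C2 and C3. The gain is the removal of the quaternary stereocentre and the allyl group in one cut; the precursor 4 has two stereocentres and a planar ring A. The forward step must be a 1,2-addition at C5 (not at C6, not conjugate, not across both oxygens), on the Re face, under conditions the sensitive dione tolerates.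

**4 ⇒ 3.** The C6 carbonyl is traced back to a C6–OMe group; the O–CH3 bond is cleaved and the arene raised to the quinone level. A 2-methoxyphenol is a latent vicinal dione, and 3 is aromatic and stable, which allows its enantiomeric purity to be raised. The forward step must deliver oxygen to the methoxy-bearing ortho carbon and not to the para carbon C7a, whose attack would open ring B.

**3 ⇒ 1 + 2.** The C3–C3a and O1–C2 bonds of ring B are cut in a formal [3+2] sense. Both components are commercial, and C2 and C3 are set together and trans. The methoxy group of 1 serves as the chelating handle for a chiral titanium promoter and later as the leaving group of the previous disconnection. The forward step needs control of regiochemistry through chelation and of absolute configuration through the chiral diolate.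

## Other disconnections considered

**Alternative 1:** (the first that comes to mind) Cut: C3–C3a and O1–C2 on a ring A that already carries allyl at C3a, then relocation of allyl from C3a to C5. Forward: acid-promoted ionisation of quinone monoketal A1, [3+2] capture of the cation by 2 to give the 3a-allyl dienone A2, then a thermal Cope shift. It is short, and the Cope step transfers configuration from C3a to C5 suprafacially. It is set aside on three grounds. The cation is achiral and unbound, so nothing controls absolute configuration. An endo-aryl approach of the E-alkene is expected to place 3-methyl and 3a-allyl cis, as in A2, so the suprafacial shift would put allyl on the methyl face of C5 and give epimer A3 rather than 7. The heat needed for the Cope step also opens the retro-Claisen escape to aromatic isomers.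

**Alternative 2:** Cut: the C5–O bond of the methoxy group, with C5 as electrophile. Forward: oxidative methoxylation (PhI(OAc)2 or Pb(OAc)4, MeOH) of 5-allylphenol A4 through its phenoxenium ion. The cation is planar and C2/C3 are remote, so both faces of C5 should be captured alike, giving 7 and A3. Positive charge also resides at C3a (para to O6), where capture gives the isomeric para-quinol ether A5. The chosen plan replaces a free cation with a carbonyl bound to a chiral catalyst and has only one carbon that can accept the nucleophile.

**Alternative 3:** Cut: C5–allyl with natural polarity (phenoxide carbon as nucleophile, allyl as electrophile). Forward: decarboxylative Tsuji–Trost dearomatisation of allyl carbonate A7, made from phenol A6, with Pd2(dba)3 and a chiral ligand. The phenoxide is ambident (O6, C7, C5, C3a). C7 is free and flanked by two oxygens, and allylation there becomes irreversible by tautomerisation to phenol A8. O- and C5-allylation can be re-ionised by zerovalent palladium, so the mixture is expected to drain to A8. In addition, A6 bears the hydroxy/methoxy pattern opposite to the one the quinone cycloaddition delivers, which costs steps.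

Key step: step 3

Assumption: the ligand enantiomers of the titanium–TADDOL promoter (step 1) and of the scandium–PyBOX catalyst (step 3) are those that deliver 2R,3R and 5S, respectively; both ligands are available as either enantiomer.

## Route

Step 1
Reactants: 1 2-methoxy-1,4-benzoquinone; 2 (E)-1,2-dimethoxy-4-(prop-1-en-1-yl)benzene
Product: 3 (2R,3R)-2-(3,4-dimethoxyphenyl)-6-methoxy-3-methyl-2,3-dihydro-1-benzofuran-5-ol
Conditions: TiCl4/Ti(OiPr)4 (1:1) pre-mixed with the appropriate enantiomer of TADDOL [trans-2,2-dimethyl-α,α,α′,α′-tetraphenyl-1,3-dioxolane-4,5-dimethanol] (1.5 equiv of the titanium diolate), CH2Cl2, −78 °C → −20 °C; recrystallisation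
Reagents that add atoms: none
Why: Lewis acid-promoted formal [3+2] cycloaddition of a 2-alkoxy-1,4-benzoquinone with a propenylarene: tetravalent titanium chelates C1=O and the methoxy oxygen of 1, the β-carbon of 2 attacks C5 of the quinone, the benzylic cation is closed by the C4 carbonyl oxygen, and enolisation gives the phenol. The stepwise closure places aryl and methyl trans, and the chiral diolate selects the alkene face, which sets C3 (R) and with it C2 (R); recrystallisation should raise the enantiomeric purity.

Step 2
Reactants: 3 (2R,3R)-2-(3,4-dimethoxyphenyl)-6-methoxy-3-methyl-2,3-dihydro-1-benzofuran-5-ol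
Product: 4 (2R,3R)-2-(3,4-dimethoxyphenyl)-3-methyl-2,3-dihydro-1-benzofuran-5,6-dione
Conditions: IBX (2-iodoxybenzoic acid, 1.1 equiv), DMF, 0 °C → rt, dark; buffered work-up, used at once
Reagents that add atoms: IBX (2-iodoxybenzoic acid), O=C1OI(=O)(O)c2ccccc12
Why: Oxidative demethylation of a 2-methoxyphenol: the phenol binds to pentavalent iodine, oxygen is transferred within the complex to the ortho carbon that bears the methoxy group, and loss of methanol gives the vicinal dione. The intramolecular delivery keeps the oxidant away from C7a (para, bearing O1), so ring B should stay closed; C2 and C3 are not involved.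

Step 3
Reactants: 4 (2R,3R)-2-(3,4-dimethoxyphenyl)-3-methyl-2,3-dihydro-1-benzofuran-5,6-dione
Product: 6 (2R,3R,5S)-5-allyl-2-(3,4-dimethoxyphenyl)-5-hydroxy-3-methyl-2,3-dihydro-1-benzofuran-6(5H)-one, via trimethylsilyl ether 5 (not isolated)
Conditions: Sc(OTf)3 (10 mol %), Ph-PyBOX (12 mol %, of the enantiomeric series that gives the 5S product), allylSiMe3 (3 equiv), Me3SiCl (20 mol %), 4 Å MS, CH2Cl2, −40 °C; then AcOH/THF/H2O, 0 °C
Reagents that add atoms: allyltrimethylsilane, C=CC[Si](C)(C)C
Why: Proposed new method: the vicinal dione of 4 should bind the Sc(OTf)3–PyBOX complex through both carbonyl oxygens, and allylSiMe3 then attacks the activated C5 carbonyl in an open, anti-SE2′ transition state; the β-silyl cation collapses by silyl transfer to oxygen to give 5, which dilute acetic acid hydrolyses to 6. The closest known reaction type is the Sc(OTf)3–PyBOX-catalysed enantioselective Hosomi–Sakurai allylation of isatins and α-keto esters, likewise chelating vicinal dicarbonyls attacked at the ketone carbon, and uncatalysed 1,2-additions of allyl metals to o-quinones give the same 6-allyl-6-hydroxycyclohexa-2,4-dienone type; what is new is chiral-Lewis-acid control on an o-benzoquinone. No ring is closed. Site selectivity is secured by the substrate: C6=O is a vinylogous ester carbonyl (O1–C7a=C7–C6=O) and is deactivated, C5=O is an enone carbonyl made more electrophilic by its carbonyl neighbour, and conjugate attack at C3a is blocked by full substitution. Chelation ties up both oxygens, which disfavours the O,O-cycloaddition mode of o-quinones and keeps the attack on carbon. The new stereocentre C5 is set by the catalyst alone: the C2-symmetric ligand shields one face of the planar chelate, and allyl must enter the Re face of C5=O (the face on which the C2 aryl group lies) to give 5S; C2 and C3 are too remote to oppose it. The adduct is the more stable of the two possible α-ketols because its carbonyl stays conjugated with O1, so a 1,2-allyl shift is not expected.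

Step 4
Reactants: 6 (2R,3R,5S)-5-allyl-2-(3,4-dimethoxyphenyl)-5-hydroxy-3-methyl-2,3-dihydro-1-benzofuran-6(5H)-one
Product: 7 (2R,3R,5S)-5-allyl-2-(3,4-dimethoxyphenyl)-5-methoxy-3-methyl-2,3-dihydro-1-benzofuran-6(5H)-one
Conditions: MeOTf (3 equiv), 2,6-di-tert-butyl-4-methylpyridine (4 equiv), CH2Cl2, 0 °C → rt
Reagents that add atoms: methyl trifluoromethanesulfonate, COS(=O)(=O)C(F)(F)F
Why: O-Methylation of a hindered tertiary alcohol with methyl triflate and a non-nucleophilic pyridine base; no alkoxide is formed, so the anionic oxy-Cope shift of allyl to C3a has no trigger, and no acid is present to ionise C2–O1. C5 is not touched and keeps its configuration.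

## Compound list

1 | 2-methoxy-1,4-benzoquinone | COC1=CC(=O)C=CC1=O | starting material
2 | (E)-1,2-dimethoxy-4-(prop-1-en-1-yl)benzene | C/C=C/c1ccc(OC)c(OC)c1 | starting material
3 | (2R,3R)-2-(3,4-dimethoxyphenyl)-6-methoxy-3-methyl-2,3-dihydro-1-benzofuran-5-ol | Oc1cc2c(cc1OC)O[C@@H](c1ccc(OC)c(OC)c1)[C@@H]2C | intermediate
4 | (2R,3R)-2-(3,4-dimethoxyphenyl)-3-methyl-2,3-dihydro-1-benzofuran-5,6-dione | O=C1C=C2C(=CC1=O)O[C@@H](c1ccc(OC)c(OC)c1)[C@@H]2C | intermediate
5 | (2R,3R,5S)-5-allyl-2-(3,4-dimethoxyphenyl)-3-methyl-5-(trimethylsilyloxy)-2,3-dihydro-1-benzofuran-6(5H)-one | C=CC[C@]1(O[Si](C)(C)C)C=C2C(=CC1=O)O[C@@H](c1ccc(OC)c(OC)c1)[C@@H]2C | intermediate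
6 | (2R,3R,5S)-5-allyl-2-(3,4-dimethoxyphenyl)-5-hydroxy-3-methyl-2,3-dihydro-1-benzofuran-6(5H)-one | C=CC[C@]1(O)C=C2C(=CC1=O)O[C@@H](c1ccc(OC)c(OC)c1)[C@@H]2C | intermediate
7 | (2R,3R,5S)-5-allyl-2-(3,4-dimethoxyphenyl)-5-methoxy-3-methyl-2,3-dihydro-1-benzofuran-6(5H)-one (CNP0109840.1) | C=CC[C@]1(OC)C=C2C(=CC1=O)O[C@@H](c1ccc(OC)c(OC)c1)[C@@H]2C | target

## Step count and least certain steps

Total step count: 4. Longest linear sequence: 4 steps (1 + 2 → 3 → 4 → 6 → 7).

**Step 3 (key step, proposed new method).** Most likely to go wrong:
- Loss of site or mode selectivity: the allylsilane may add in a conjugate sense at the free ring positions C7 or C4 with rearomatisation, or across both oxygens, because o-quinones are also Michael acceptors and heterodienes.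
- Ionisation of the C2–O1 bond by the Lewis acid, with capture of the benzylic cation, because the bound dione is a good leaving group.
- Tautomerisation of the dione through C3–H toward an aromatic benzofuran.
- Insufficient facial discrimination, because the two flanks of C5 (acyl and vinyl) are both sp2.

Fallback, from 4 and with known chemistry only: the allyl group is delivered without induction by preformed allylindium sesquibromide ((C3H5)3In2Br3, from allyl bromide and In, THF, −78 °C), a closed-transition-state 1,2-addition of an allyl metal to a quinone carbonyl. This should give 6 together with its C5 epimer, (2R,3R,5R)-5-allyl-2-(3,4-dimethoxyphenyl)-5-hydroxy-3-methyl-2,3-dihydro-1-benzofuran-6(5H)-one F1. The two are diastereomers and are separated by chromatography; the route is rejoined at 6.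

**Step 4.** Most likely to go wrong: slow reaction at the hindered, hydrogen-bonded tertiary hydroxyl; competing methylation of the vinylogous ester carbonyl oxygen; or a [3,3] shift of allyl toward C3a if any alkoxide forms. Fallback, from 6: the shift is accepted instead of avoided. Base and a hard methylating agent (K2CO3, Me2SO4, acetone, rt) should convert the alkoxide of 6 by anionic oxy-Cope shift and O-methylation of the resulting enolate into (2R,3R,3aR)-3a-allyl-2-(3,4-dimethoxyphenyl)-5-methoxy-3-methyl-3,3a-dihydro-1-benzofuran-6(2H)-one F2. Gentle warming of F2 (toluene, 80 °C) should return allyl to C5 by Cope rearrangement. Both shifts are suprafacial, so allyl stays on the face set in step 3, and the route is rejoined at 7.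

**Step 2.** Most likely to go wrong: oxygen transfer to the free ortho carbon C4 instead of the methoxy-bearing C6; one-electron oxidation with attack at C7a and opening of ring B; or tautomerisation of the dione during work-up. Fallback, from 2: the oxygen at C6 is carried as a benzyl ether instead of a methyl ether. The cycloaddition of step 1 is run with 2-(benzyloxy)-1,4-benzoquinone F3 to give (2R,3R)-6-(benzyloxy)-2-(3,4-dimethoxyphenyl)-3-methyl-2,3-dihydro-1-benzofuran-5-ol F4. Hydrogenolysis (H2, Pd on carbon (Pd/C), EtOAc) frees (2R,3R)-2-(3,4-dimethoxyphenyl)-3-methyl-2,3-dihydro-1-benzofuran-5,6-diol F5. A plain two-electron oxidation of the catechol (Ag2O, Na2SO4, Et2O, 0 °C) rejoins the route at 4.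

**Step 1.** Most likely to go wrong: incomplete enantioselection by the stoichiometric chiral promoter, and partial diversion of the zwitterion into the [2+2] manifold at low temperature. Fallback, from 1 and 2: the cycloaddition is run with achiral TiCl4/Ti(OiPr)4, which should give 3 as a racemate with its enantiomer, (2S,3S)-2-(3,4-dimethoxyphenyl)-6-methoxy-3-methyl-2,3-dihydro-1-benzofuran-5-ol F6. The phenol is resolved by preparative chromatography on a chiral stationary phase, and the route is rejoined at 3.

## Further compounds

F1 | step 3 | (2R,3R,5R)-5-allyl-2-(3,4-dimethoxyphenyl)-5-hydroxy-3-methyl-2,3-dihydro-1-benzofuran-6(5H)-one | C=CC[C@@]1(O)C=C2C(=CC1=O)O[C@@H](c1ccc(OC)c(OC)c1)[C@@H]2C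
F2 | step 4 | (2R,3R,3aR)-3a-allyl-2-(3,4-dimethoxyphenyl)-5-methoxy-3-methyl-3,3a-dihydro-1-benzofuran-6(2H)-one | C=CC[C@@]12C=C(OC)C(=O)C=C1O[C@@H](c1ccc(OC)c(OC)c1)[C@@H]2C
F3 | step 2 | 2-(benzyloxy)-1,4-benzoquinone | O=C1C=CC(=O)C(OCc2ccccc2)=C1
F4 | step 2 | (2R,3R)-6-(benzyloxy)-2-(3,4-dimethoxyphenyl)-3-methyl-2,3-dihydro-1-benzofuran-5-ol | Oc1cc2c(cc1OCc1ccccc1)O[C@@H](c1ccc(OC)c(OC)c1)[C@@H]2C
F5 | step 2 | (2R,3R)-2-(3,4-dimethoxyphenyl)-3-methyl-2,3-dihydro-1-benzofuran-5,6-diol | Oc1cc2c(cc1O)O[C@@H](c1ccc(OC)c(OC)c1)[C@@H]2C
F6 | step 1 | (2S,3S)-2-(3,4-dimethoxyphenyl)-6-methoxy-3-methyl-2,3-dihydro-1-benzofuran-5-ol | Oc1cc2c(cc1OC)O[C@H](c1ccc(OC)c(OC)c1)[C@H]2C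
A1 | alternative 1 | 2-allyl-4,4,5-trimethoxycyclohexa-2,5-dien-1-one | C=CCC1=CC(OC)(OC)C(OC)=CC1=O
A2 | alternative 1 | (2R,3R,3aS)-rel-3a-allyl-2-(3,4-dimethoxyphenyl)-5-methoxy-3-methyl-3,3a-dihydro-1-benzofuran-6(2H)-one (racemic) | C=CC[C@]12C=C(OC)C(=O)C=C1O[C@@H](c1ccc(OC)c(OC)c1)[C@@H]2C
A3 | alternative 1 | (2R,3R,5R)-5-allyl-2-(3,4-dimethoxyphenyl)-5-methoxy-3-methyl-2,3-dihydro-1-benzofuran-6(5H)-one (C5 epimer of 7; racemic in alternative 1) | C=CC[C@@]1(OC)C=C2C(=CC1=O)O[C@@H](c1ccc(OC)c(OC)c1)[C@@H]2C
A4 | alternative 2 | (2R,3R)-5-allyl-2-(3,4-dimethoxyphenyl)-3-methyl-2,3-dihydro-1-benzofuran-6-ol | C=CCc1cc2c(cc1O)O[C@@H](c1ccc(OC)c(OC)c1)[C@@H]2C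
A5 | alternative 2 | (2R,3S,3aS)-5-allyl-2-(3,4-dimethoxyphenyl)-3a-methoxy-3-methyl-3,3a-dihydro-1-benzofuran-6(2H)-one (one of the two C3a epimers) | CO[C@]12C=C(CC=C)C(=O)C=C1O[C@@H](c1ccc(OC)c(OC)c1)[C@@H]2C
A6 | alternative 3 | (2R,3R)-2-(3,4-dimethoxyphenyl)-5-methoxy-3-methyl-2,3-dihydro-1-benzofuran-6-ol | COc1cc2c(cc1O)O[C@@H](c1ccc(OC)c(OC)c1)[C@@H]2C
A7 | alternative 3 | allyl (2R,3R)-2-(3,4-dimethoxyphenyl)-5-methoxy-3-methyl-2,3-dihydro-1-benzofuran-6-yl carbonate | COc1cc2c(cc1OC(=O)OCC=C)O[C@@H](c1ccc(OC)c(OC)c1)[C@@H]2C
A8 | alternative 3 | (2R,3R)-7-allyl-2-(3,4-dimethoxyphenyl)-5-methoxy-3-methyl-2,3-dihydro-1-benzofuran-6-ol | COc1cc2c(c(CC=C)c1O)O[C@@H](c1ccc(OC)c(OC)c1)[C@@H]2C
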